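**Retrosynthetic overview**
- Target 14 ⇒ myrcene 13 + 2'-hydroxychalcone 12 by a late, catalytic enantioselective [4+2] cycloaddition. This step builds the cyclohexene and sets both stereocentres (C1, C6).
- Chalcone 12 ⇒ hexasubstituted aryl bromide 7 + cinnamaldehyde 8 (Br/Li exchange, 1,2-addition, oxidation, MOM removal).
- Bromide 7 ⇒ 5-methoxyresorcinol 1 by MOM protection, two directed ortho-metalations (C-methyl, then CO2Me) and bromination.
- Ring order: the benzene ring is bought and fully substituted first; the cyclohexene is the only ring formed, in the last step.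

Assumption: the target is the trans-(1R,6R) isomer encoded by the SMILES; MOM = methoxymethyl; (S,S)-t-Bu-box = 2,2'-(propane-2,2-diyl)bis[(4S)-4-tert-butyl-4,5-dihydro-1,3-oxazole].

**Route**

Step 1
Reactants: 1 5-methoxybenzene-1,3-diol
Product: 2 1-methoxy-3,5-bis(methoxymethoxy)benzene
Conditions: NaH, MOMCl, DMF, 0 °C to rt
Reagents that add atoms: chloromethyl methyl ether (MOMCl), COCCl
Why: Williamson-type O-alkylation of both phenoxides by the reactive α-chloro ether protects the phenols and installs the ortho-directing groups used in steps 2 and 3.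

Step 2
Reactants: 2 1-methoxy-3,5-bis(methoxymethoxy)benzene
Product: 4 5-methoxy-1,3-bis(methoxymethoxy)-2-methylbenzene, via aryllithium 3 (not isolated)
Conditions: n-BuLi, THF, 0 °C to rt; then MeI, 0 °C
Reagents that add atoms: iodomethane (MeI), CI
Why: Directed ortho-metalation goes to the ring position flanked by the two chelating MOM ethers (stronger directing groups than OMe), and the aryllithium is methylated by SN2 attack on MeI to give a symmetrical product.

Step 3
Reactants: 4 5-methoxy-1,3-bis(methoxymethoxy)-2-methylbenzene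
Product: 6 methyl 6-methoxy-2,4-bis(methoxymethoxy)-3-methylbenzoate, via aryllithium 5 (not isolated)
Conditions: n-BuLi, TMEDA, THF, 0 °C; then cannulate into ClCO2Me, THF, −78 °C
Reagents that add atoms: methyl chloroformate, COC(=O)Cl
Why: A second directed ortho-metalation can only take one of the two equivalent ring C–H bonds lying between OMOM and OMe, and inverse addition of the hindered aryllithium to excess chloroformate (acyl substitution) gives the ester without over-addition.

Step 4
Reactants: 6 methyl 6-methoxy-2,4-bis(methoxymethoxy)-3-methylbenzoate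
Product: 7 methyl 3-bromo-2-methoxy-4,6-bis(methoxymethoxy)-5-methylbenzoate
Conditions: NBS, MeCN, 0 °C to rt, dark
Reagents that add atoms: N-bromosuccinimide (NBS), O=C1CCC(=O)N1Br
Why: Electrophilic aromatic bromination at the single remaining ring position, which is activated by two ortho and one para oxygen substituents.

Step 5
Reactants: 7 methyl 3-bromo-2-methoxy-4,6-bis(methoxymethoxy)-5-methylbenzoate, 8 (2E)-3-phenylprop-2-enal
Product: 10 methyl 3-[(2E)-1-hydroxy-3-phenylprop-2-en-1-yl]-2-methoxy-4,6-bis(methoxymethoxy)-5-methylbenzoate (racemic), via aryllithium 9 (not isolated)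
Conditions: n-BuLi, THF, −78 °C, 15 min; then 8, −78 °C; H2O
Reagents that add atoms: none
Why: Bromine–lithium exchange at −78 °C outruns attack on the doubly ortho-flanked methyl ester, and the aryllithium adds 1,2 to the enal (carbonyl addition) to give a racemic carbinol whose stereocentre is erased in step 6.

Step 6
Reactants: 10 methyl 3-[(2E)-1-hydroxy-3-phenylprop-2-en-1-yl]-2-methoxy-4,6-bis(methoxymethoxy)-5-methylbenzoate
Product: 11 methyl 2-methoxy-4,6-bis(methoxymethoxy)-5-methyl-3-[(2E)-3-phenylprop-2-enoyl]benzoate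
Conditions: MnO2 (activated, excess), CH2Cl2, rt
Reagents that add atoms: none
Why: MnO2 oxidation is selective for the allylic/benzylic alcohol and leaves the MOM ethers, the ester and the E-alkene untouched.

Step 7
Reactants: 11 methyl 2-methoxy-4,6-bis(methoxymethoxy)-5-methyl-3-[(2E)-3-phenylprop-2-enoyl]benzoate
Product: 12 methyl 2,4-dihydroxy-6-methoxy-3-methyl-5-[(2E)-3-phenylprop-2-enoyl]benzoate
Conditions: 3 M HCl (aq), MeOH, 40 °C
Reagents that add atoms: none
Why: Acid-catalysed acetal exchange with methanol removes both MOM ethers under conditions too mild for flavanone ring closure, and methanol as solvent makes any ester exchange degenerate.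

Step 8
Reactants: 12 methyl 2,4-dihydroxy-6-methoxy-3-methyl-5-[(2E)-3-phenylprop-2-enoyl]benzoate, 13 7-methyl-3-methylideneocta-1,6-diene (myrcene)
Product: 14 methyl 2,4-dihydroxy-6-methoxy-3-methyl-5-[(1R,6R)-4-(4-methylpent-3-en-1-yl)-6-phenylcyclohex-3-ene-1-carbonyl]benzoate
Conditions: Cu(OTf)2 (10 mol%), (S,S)-t-Bu-box (11 mol%), 2,6-di-tert-butylpyridine (10 mol%), 13 (5 equiv), 4 Å MS, CH2Cl2, 0 °C to rt
Reagents that add atoms: none
Why: Proposed new method: the ortho-hydroxy aryl ketone of 12 should bind the divalent copper centre of the C2-symmetric bis(oxazoline) complex as a six-membered phenoxide–carbonyl chelate in the square plane (the hindered pyridine shuttles the phenol proton and releases the product), which lowers the enone LUMO, holds the enone s-cis (the flanking 6-OMe disfavours s-trans) and lets one tert-butyl group block the α-Si/β-Si face, so myrcene adds suprafacially to the α-Re/β-Re face of the E-alkene with the usual para regiochemistry in an enantioselective Diels–Alder reaction giving the trans-(1R,6R) adduct; the closest known reaction type is the Cu(OTf)2–bis(oxazoline)-catalysed Diels–Alder reaction of two-point-binding dienophiles (N-enoyl oxazolidinones, α'-hydroxy enones), together with chiral-borate-promoted cycloadditions of 2'-hydroxychalcones.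

**Compound list**
1 | 5-methoxybenzene-1,3-diol (5-methoxyresorcinol) | COc1cc(O)cc(O)c1 | starting material
2 | 1-methoxy-3,5-bis(methoxymethoxy)benzene | COCOc1cc(OC)cc(OCOC)c1 | intermediate
3 | [4-methoxy-2,6-bis(methoxymethoxy)phenyl]lithium | [Li]c1c(OCOC)cc(OC)cc1OCOC | intermediate
4 | 5-methoxy-1,3-bis(methoxymethoxy)-2-methylbenzene | Cc1c(OCOC)cc(OC)cc1OCOC | intermediate
5 | [6-methoxy-2,4-bis(methoxymethoxy)-3-methylphenyl]lithium | [Li]c1c(OC)cc(OCOC)c(C)c1OCOC | intermediate
6 | methyl 6-methoxy-2,4-bis(methoxymethoxy)-3-methylbenzoate | COC(=O)c1c(OC)cc(OCOC)c(C)c1OCOC | intermediate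
7 | methyl 3-bromo-2-methoxy-4,6-bis(methoxymethoxy)-5-methylbenzoate | COC(=O)c1c(OC)c(Br)c(OCOC)c(C)c1OCOC | intermediate
8 | (2E)-3-phenylprop-2-enal (cinnamaldehyde) | O=C/C=C/c1ccccc1 | starting material
9 | [2-methoxy-3-(methoxycarbonyl)-4,6-bis(methoxymethoxy)-5-methylphenyl]lithium | COC(=O)c1c(OC)c([Li])c(OCOC)c(C)c1OCOC | intermediate
10 | methyl 3-[(2E)-1-hydroxy-3-phenylprop-2-en-1-yl]-2-methoxy-4,6-bis(methoxymethoxy)-5-methylbenzoate (racemic) | COC(=O)c1c(OC)c(C(O)/C=C/c2ccccc2)c(OCOC)c(C)c1OCOC | intermediate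
11 | methyl 2-methoxy-4,6-bis(methoxymethoxy)-5-methyl-3-[(2E)-3-phenylprop-2-enoyl]benzoate | COC(=O)c1c(OC)c(C(=O)/C=C/c2ccccc2)c(OCOC)c(C)c1OCOC | intermediate
12 | methyl 2,4-dihydroxy-6-methoxy-3-methyl-5-[(2E)-3-phenylprop-2-enoyl]benzoate | COC(=O)c1c(O)c(C)c(O)c(C(=O)/C=C/c2ccccc2)c1OC | intermediate
13 | 7-methyl-3-methylideneocta-1,6-diene (myrcene) | C=CC(=C)CCC=C(C)C | starting material
14 | methyl 2,4-dihydroxy-6-methoxy-3-methyl-5-[(1R,6R)-4-(4-methylpent-3-en-1-yl)-6-phenylcyclohex-3-ene-1-carbonyl]benzoate | COC(=O)c1c(O)c(C)c(O)c(C(=O)[C@@H]2CC=C(CCC=C(C)C)C[C@H]2c2ccccc2)c1OC | target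

**Step count**
Total steps: 8. Longest linear sequence: 8 steps (1 → 14).

**Three steps most likely to fail**

Step 8 (the proposed new cycloaddition). The monocationic phenoxide chelate may activate the enone too weakly. The salicylate unit (2-OH/CO2Me) or the product may sequester copper. The facial sense rests on a model; if it proves opposite, the (R,R) ligand is used. Fallback, known chemistry, sets out from bromide 7 and comes back to the route at target 14. Benzaldehyde and 3-hydroxy-3-methylbutan-2-one are condensed (LiOH, MeOH/H2O) to the two-point-binding template (E)-4-hydroxy-4-methyl-1-phenylpent-1-en-3-one F1. Its known Cu(OTf)2/(S,S)-t-Bu-box-catalysed Diels–Alder reaction with myrcene 13 gives 2-hydroxy-2-methyl-1-[(1R,6R)-4-(4-methylpent-3-en-1-yl)-6-phenylcyclohex-3-en-1-yl]propan-1-one F2. NaBH4 reduction gives 1-[(1R,6R)-4-(4-methylpent-3-en-1-yl)-6-phenylcyclohex-3-en-1-yl]-2-methylpropane-1,2-diol F3, and NaIO4 cleavage gives (1R,6R)-4-(4-methylpent-3-en-1-yl)-6-phenylcyclohex-3-ene-1-carbaldehyde F4. Aryllithium 9, made from 7 as in step 5, adds to F4 to give methyl 3-{hydroxy[(1R,6R)-4-(4-methylpent-3-en-1-yl)-6-phenylcyclohex-3-en-1-yl]methyl}-2-methoxy-4,6-bis(methoxymethoxy)-5-methylbenzoate F5. Dess–Martin oxidation gives methyl 2-methoxy-4,6-bis(methoxymethoxy)-5-methyl-3-[(1R,6R)-4-(4-methylpent-3-en-1-yl)-6-phenylcyclohex-3-ene-1-carbonyl]benzoate F6, and HCl/MeOH at rt removes both MOM groups to give 14.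

Step 5 (Br/Li exchange beside an ester). n-BuLi or aryllithium 9 may attack the methyl ester, or 1-bromobutane may alkylate 9. Fallback sets out from ester 6 and comes back at chalcone 12, avoiding organolithium chemistry once the ester is in place. HCl/MeOH converts 6 to methyl 2,4-dihydroxy-6-methoxy-3-methylbenzoate F7. Friedel–Crafts acetylation (Ac2O, BF3·OEt2, 60 °C, aqueous work-up) at the only free ring position gives methyl 3-acetyl-4,6-dihydroxy-2-methoxy-5-methylbenzoate F8. Claisen–Schmidt condensation with benzaldehyde (KOH, MeOH, rt, then dilute acid) gives 12; the doubly ortho-flanked ester resists saponification.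

Step 3 (second ortho-metalation and methoxycarbonylation). Lateral lithiation of the methyl group between the two MOM ethers, or double addition of 5 to the chloroformate, may lower the yield. The regioselectivity of the lithiation in step 2 carries a related risk and is checked by the symmetry of 4 in the NMR spectrum. Fallback sets out from 4 and comes back at 6. NBS (1.0 equiv, MeCN, 0 °C) gives 2-bromo-1-methoxy-3,5-bis(methoxymethoxy)-4-methylbenzene F9. Methoxycarbonylation (Pd(OAc)2, Xantphos, CO, MeOH, Na2CO3, 100 °C; oxidative addition to zerovalent palladium, CO insertion, methanolysis) gives 6.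

Further compounds
F1 | step 8 | (E)-4-hydroxy-4-methyl-1-phenylpent-1-en-3-one | CC(C)(O)C(=O)/C=C/c1ccccc1
F2 | step 8 | 2-hydroxy-2-methyl-1-[(1R,6R)-4-(4-methylpent-3-en-1-yl)-6-phenylcyclohex-3-en-1-yl]propan-1-one | CC(C)(O)C(=O)[C@@H]1CC=C(CCC=C(C)C)C[C@H]1c1ccccc1
F3 | step 8 | 1-[(1R,6R)-4-(4-methylpent-3-en-1-yl)-6-phenylcyclohex-3-en-1-yl]-2-methylpropane-1,2-diol (carbinol epimers) | CC(C)(O)C(O)[C@@H]1CC=C(CCC=C(C)C)C[C@H]1c1ccccc1
F4 | step 8 | (1R,6R)-4-(4-methylpent-3-en-1-yl)-6-phenylcyclohex-3-ene-1-carbaldehyde | O=C[C@@H]1CC=C(CCC=C(C)C)C[C@H]1c1ccccc1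
F5 | step 8 | methyl 3-{hydroxy[(1R,6R)-4-(4-methylpent-3-en-1-yl)-6-phenylcyclohex-3-en-1-yl]methyl}-2-methoxy-4,6-bis(methoxymethoxy)-5-methylbenzoate (carbinol epimers) | COC(=O)c1c(OC)c(C(O)[C@@H]2CC=C(CCC=C(C)C)C[C@H]2c2ccccc2)c(OCOC)c(C)c1OCOC
F6 | step 8 | methyl 2-methoxy-4,6-bis(methoxymethoxy)-5-methyl-3-[(1R,6R)-4-(4-methylpent-3-en-1-yl)-6-phenylcyclohex-3-ene-1-carbonyl]benzoate | COC(=O)c1c(OC)c(C(=O)[C@@H]2CC=C(CCC=C(C)C)C[C@H]2c2ccccc2)c(OCOC)c(C)c1OCOC
F7 | step 5 | methyl 2,4-dihydroxy-6-methoxy-3-methylbenzoate | COC(=O)c1c(OC)cc(O)c(C)c1O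
F8 | step 5 | methyl 3-acetyl-4,6-dihydroxy-2-methoxy-5-methylbenzoate | COC(=O)c1c(OC)c(C(C)=O)c(O)c(C)c1O
F9 | step 3 | 2-bromo-1-methoxy-3,5-bis(methoxymethoxy)-4-methylbenzene | Brc1c(OC)cc(OCOC)c(C)c1OCOC
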